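**Retrosynthetic overview**

- The strategy rests on ring A carrying three oxygens with different roles: O1 on C8a is the ring ether, O5 is galloylated and O7 is a free phenol. Ring A is therefore built last, so that each oxygen arrives in its own state and O5 never has to be told apart from O7.
- Target 28 ⇒ (hydrogenolysis of nine benzyl ethers; acylation of O3 and O5) 3,5-diol 23 ⇒ (MOM removal) 5-phenol 22.
- Ring A of 22 ⇒ cut C8–C8a and C4a–C5: C8a-stannylated dihydropyran 13 (ring C, carrying ring B and both stereocentres) plus 3-benzyloxy-4-chlorocyclobutenone 18, joined by Stille coupling, 4π opening and 6π closure.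
- 13 ⇒ ketene acetal phosphate ⇒ δ-lactone ⇒ ring-closing metathesis of an acrylate ⇒ syn-alkoxyallylboration of 3,4-bis(benzyloxy)benzaldehyde (sets C2 and C3); 18 ⇒ chloroketene plus ethoxyacetylene, then alkoxy exchange.
- Ring order: ring B and the galloyl rings are bought; ring C closes in step 3; ring A closes in step 9.

Key step: step 9

Remark on the chemistry: 3-(methoxymethoxy)prop-1-ene, ethoxyacetylene (hexane solution) and 3,4,5-tris(benzyloxy)benzoic acid are taken as catalogue compounds, and the borane derived from (+)-α-pinene is assumed to attack the Si face of the aryl aldehyde as the parent allylborane does.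

**Route**

Step 1
Reactants: 1 3,4-bis(benzyloxy)benzaldehyde; 2 3-(methoxymethoxy)prop-1-ene
Product: 7 (1R,2R)-1-[3,4-bis(benzyloxy)phenyl]-2-(methoxymethoxy)but-3-en-1-ol, via allyllithium 3 (not isolated), via lithium borate complex 4 (not isolated), via Z-alkoxyallylborane 5 (not isolated), via borinate adduct 6 (not isolated)
Conditions: 2, s-BuLi, THF, −78 °C; (−)-Ipc2BOMe; BF3·OEt2; 1, −78 °C → rt; then NaOH, H2O2
Reagents that add atoms: none
Why: Brown alkoxyallylboration, in which the chelated (Z)-allyllithium 3 is carried through borate 4 to the (Z)-γ-alkoxyallylborane 5, whose chair-like six-membered transition state turns the Z geometry into the syn relationship while the isopinocampheyl groups direct attack to the Si face of 1, so that both centres should be set as (1R,2R).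

Step 2
Reactants: 7 (1R,2R)-1-[3,4-bis(benzyloxy)phenyl]-2-(methoxymethoxy)but-3-en-1-ol
Product: 8 (1R,2R)-1-[3,4-bis(benzyloxy)phenyl]-2-(methoxymethoxy)but-3-en-1-yl prop-2-enoate
Conditions: acryloyl chloride, Et3N, DMAP (cat.), CH2Cl2, 0 °C
Reagents that add atoms: acryloyl chloride, C=CC(=O)Cl
Why: DMAP-catalysed O-acylation of the secondary benzylic alcohol under basic conditions, which should leave the acid-sensitive MOM ether and the stereocentres untouched.

Step 3
Reactants: 8 (1R,2R)-1-[3,4-bis(benzyloxy)phenyl]-2-(methoxymethoxy)but-3-en-1-yl prop-2-enoate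
Product: 9 (5R,6R)-6-[3,4-bis(benzyloxy)phenyl]-5-(methoxymethoxy)-5,6-dihydro-2H-pyran-2-one
Conditions: second-generation Grubbs catalyst RuCl2(=CHPh)(PCy3)(H2IMes) (5 mol%), CH2Cl2 (0.01 M), 40 °C
Reagents that add atoms: none
Why: Ring-closing metathesis of an acrylate with a monosubstituted alkene, a standard entry to 5,6-dihydropyran-2-ones, should close ring C with loss of ethene and without touching C5 or C6.

Step 4
Reactants: 9 (5R,6R)-6-[3,4-bis(benzyloxy)phenyl]-5-(methoxymethoxy)-5,6-dihydro-2H-pyran-2-one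
Product: 10 (5R,6R)-6-[3,4-bis(benzyloxy)phenyl]-5-(methoxymethoxy)tetrahydro-2H-pyran-2-one
Conditions: H2 (3 bar), RhCl(PPh3)3 (10 mol%), toluene, 45 °C
Reagents that add atoms: none
Why: Homogeneous rhodium-catalysed hydrogenation should saturate the unhindered cis-disubstituted C3–C4 alkene while, unlike palladium on carbon, sparing the benzyl ethers and the benzylic lactone C6–O bond.

Step 5
Reactants: 10 (5R,6R)-6-[3,4-bis(benzyloxy)phenyl]-5-(methoxymethoxy)tetrahydro-2H-pyran-2-one
Product: 12 (2R,3R)-2-[3,4-bis(benzyloxy)phenyl]-3-(methoxymethoxy)-3,4-dihydro-2H-pyran-6-yl diphenyl phosphate, via potassium enolate 11 (not isolated)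
Conditions: (PhO)2P(O)Cl, then KN(SiMe3)2, THF/HMPA, −78 °C
Reagents that add atoms: diphenyl chlorophosphate, O=P(Cl)(Oc1ccccc1)Oc1ccccc1
Why: O-phosphorylation of a lactone enolate to the ketene acetal phosphate, where trapping in situ should suppress Claisen self-condensation and the only acidic position is the C3 methylene.

Step 6
Reactants: 12 (2R,3R)-2-[3,4-bis(benzyloxy)phenyl]-3-(methoxymethoxy)-3,4-dihydro-2H-pyran-6-yl diphenyl phosphate
Product: 13 (2R,3R)-2-[3,4-bis(benzyloxy)phenyl]-3-(methoxymethoxy)-6-(trimethylstannyl)-3,4-dihydro-2H-pyran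
Conditions: Me3SnSnMe3, Pd(PPh3)4 (5 mol%), LiCl, THF, 65 °C; purification on Et3N-deactivated silica
Reagents that add atoms: hexamethylditin, C[Sn](C)(C)[Sn](C)(C)C
Why: Palladium-catalysed stannylation of a lactone-derived ketene acetal phosphate with a distannane (oxidative addition into C–OP, Sn-to-Pd transfer, reductive elimination) should place tin on the future C8a under neutral conditions.

Step 7
Reactants: 14 chloroacetyl chloride; 15 ethoxyacetylene
Product: 17 4-chloro-3-ethoxycyclobut-2-en-1-one (racemic), via chloroketene 16 (not isolated)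
Conditions: 14 added slowly to 15 (2 equiv) and Et3N, Et2O, 0 °C → rt
Reagents that add atoms: none
Why: Ketene–ynol ether [2+2] cycloaddition, in which the nucleophilic terminal carbon of 15 bonds to the ketene carbonyl carbon, so the chlorine should end on the sp3 carbon next to the ethoxy-bearing carbon.

Step 8
Reactants: 17 4-chloro-3-ethoxycyclobut-2-en-1-one
Product: 18 3-(benzyloxy)-4-chlorocyclobut-2-en-1-one (racemic)
Conditions: BnOH (5 equiv), camphorsulfonic acid (5 mol%), toluene, 30 °C, reduced pressure (EtOH removed)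
Reagents that add atoms: benzyl alcohol, OCc1ccccc1
Why: Acid-catalysed alkoxy exchange of a vinylogous ester by addition–elimination at C3, as known for squarate esters and 3-alkoxyenones, driven by removal of ethanol and run cold to avoid enolisation toward C4.

Step 9
Reactants: 13 (2R,3R)-2-[3,4-bis(benzyloxy)phenyl]-3-(methoxymethoxy)-6-(trimethylstannyl)-3,4-dihydro-2H-pyran; 18 3-(benzyloxy)-4-chlorocyclobut-2-en-1-one
Product: 22 (2R,3R)-7-(benzyloxy)-2-[3,4-bis(benzyloxy)phenyl]-3-(methoxymethoxy)chroman-5-ol, via 4-alkenylcyclobutenone 19 (not isolated), via dienylketene 20 (not isolated), via cyclohexadienone 21 (not isolated)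
Conditions: Pd2(dba)3 (2.5 mol%), tri(2-furyl)phosphine (10 mol%), dioxane, 50 °C, then 100 °C
Reagents that add atoms: none
Why: Zerovalent palladium inserts into the allylic, α-keto C–Cl bond of 18, the alkenyl group of 13 moves from tin to palladium and reductive elimination forms C8–C8a in 19; at 100 °C the strained ring of 19 opens reversibly (4π, conrotatory) to dienylketene 20, whose electrophilic ketene carbon (future C5) bonds to the nucleophilic enol ether β-carbon C4a. The closest known reaction is the Stille coupling of 4-chlorocyclobutenones with alkenylstannanes followed by thermal benzannulation to phenols. Ring A closes by a thermal disrotatory 6π electrocyclisation to dienone 21, which enolises irreversibly to the phenol. No stereocentre is created, since the transient centres at C4 of 19 and C4a of 21 vanish on aromatisation and C2 and C3 are spectators under the neutral, base-free conditions. Regiochemistry is fixed by connectivity, because only the chlorine-bearing carbon can couple and only C4a is within reach of the ketene carbon, so O1 comes from the pyran, O7 from the benzyl enol ether and O5 appears as the only free phenol. Staging the temperature should keep the acid-sensitive stannane away from the phenolic product until transmetalation is complete.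

Step 10
Reactants: 22 (2R,3R)-7-(benzyloxy)-2-[3,4-bis(benzyloxy)phenyl]-3-(methoxymethoxy)chroman-5-ol
Product: 23 (2R,3R)-7-(benzyloxy)-2-[3,4-bis(benzyloxy)phenyl]chromane-3,5-diol
Conditions: ZnBr2, n-PrSH, CH2Cl2, 0 °C, short reaction time
Reagents that add atoms: none
Why: Lewis acid-assisted thiolytic cleavage of the MOM acetal, in which the thiol traps the methoxymethyl cation before it can alkylate the electron-rich ring A, and which should not affect the benzyl ethers.

Step 11
Reactants: 24 3,4,5-tris(benzyloxy)benzoic acid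
Product: 25 3,4,5-tris(benzyloxy)benzoyl chloride
Conditions: (COCl)2, DMF (cat.), CH2Cl2, 0 °C → rt; concentrated and used crude
Reagents that add atoms: oxalyl chloride, O=C(Cl)C(=O)Cl
Why: Standard acid chloride formation through the Vilsmeier-type chloroiminium catalyst, giving only gaseous by-products.

Step 12
Reactants: 23 (2R,3R)-7-(benzyloxy)-2-[3,4-bis(benzyloxy)phenyl]chromane-3,5-diol; 25 3,4,5-tris(benzyloxy)benzoyl chloride
Product: 27 7,3',4'-tri-O-benzyl-epicatechin 3,5-bis[3,4,5-tris(benzyloxy)benzoate], via 5-O-monoester 26 (not isolated)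
Conditions: 25 (3 equiv), Et3N, DMAP, CH2Cl2, 0 °C → rt
Reagents that add atoms: none
Why: DMAP-catalysed acylation, in which the phenol O5 is expected to react first and the hindered axial O3 second with excess acyl chloride, under conditions that do not epimerise C2 or C3.

Step 13
Reactants: 27 7,3',4'-tri-O-benzyl-epicatechin 3,5-bis[3,4,5-tris(benzyloxy)benzoate]
Product: 28 epicatechin 3,5-di-O-gallate
Conditions: H2 (1 atm), Pd(OH)2/C, THF/MeOH, rt; filtration and concentration under argon
Reagents that add atoms: none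
Why: Neutral hydrogenolysis should remove all nine O-benzyl groups while the two gallate esters and the benzylic C2–O1 ether of the flavan survive, as is usual for catechin gallates.

**Compound list**

1 | 3,4-bis(benzyloxy)benzaldehyde | O=Cc1ccc(OCc2ccccc2)c(OCc2ccccc2)c1 | starting material
2 | 3-(methoxymethoxy)prop-1-ene | C=CCOCOC | starting material
3 | (Z)-3-(methoxymethoxy)allyllithium | [Li]C/C=C\OCOC | intermediate (not isolated)
4 | lithium [(Z)-3-(methoxymethoxy)allyl](methoxy)bis(isopinocampheyl)borate | [Li+].CO[B-](C/C=C\OCOC)([C@@H]1C[C@@H]2C[C@H]([C@H]1C)C2(C)C)[C@@H]1C[C@@H]2C[C@H]([C@H]1C)C2(C)C | intermediate (not isolated)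
5 | [(Z)-3-(methoxymethoxy)allyl]bis(isopinocampheyl)borane, Ipc from (+)-α-pinene | COCO/C=C\CB([C@@H]1C[C@@H]2C[C@H]([C@H]1C)C2(C)C)[C@@H]1C[C@@H]2C[C@H]([C@H]1C)C2(C)C | intermediate (not isolated)
6 | bis(isopinocampheyl)borinate of alcohol 7 | C=C[C@@H](OCOC)[C@@H](c1ccc(OCc2ccccc2)c(OCc2ccccc2)c1)OB([C@@H]1C[C@@H]2C[C@H]([C@H]1C)C2(C)C)[C@@H]1C[C@@H]2C[C@H]([C@H]1C)C2(C)C | intermediate (not isolated)
7 | (1R,2R)-1-[3,4-bis(benzyloxy)phenyl]-2-(methoxymethoxy)but-3-en-1-ol | C=C[C@@H](OCOC)[C@@H](c1ccc(OCc2ccccc2)c(OCc2ccccc2)c1)O | intermediate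
8 | (1R,2R)-1-[3,4-bis(benzyloxy)phenyl]-2-(methoxymethoxy)but-3-en-1-yl prop-2-enoate | C=C[C@@H](OCOC)[C@@H](c1ccc(OCc2ccccc2)c(OCc2ccccc2)c1)OC(=O)C=C | intermediate
9 | (5R,6R)-6-[3,4-bis(benzyloxy)phenyl]-5-(methoxymethoxy)-5,6-dihydro-2H-pyran-2-one | O=C1C=C[C@@H](OCOC)[C@@H](c2ccc(OCc3ccccc3)c(OCc3ccccc3)c2)O1 | intermediate
10 | (5R,6R)-6-[3,4-bis(benzyloxy)phenyl]-5-(methoxymethoxy)tetrahydro-2H-pyran-2-one | O=C1CC[C@@H](OCOC)[C@@H](c2ccc(OCc3ccccc3)c(OCc3ccccc3)c2)O1 | intermediate
11 | potassium enolate of lactone 10 | [K+].[O-]C1=CC[C@@H](OCOC)[C@@H](c2ccc(OCc3ccccc3)c(OCc3ccccc3)c2)O1 | intermediate (not isolated)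
12 | (2R,3R)-2-[3,4-bis(benzyloxy)phenyl]-3-(methoxymethoxy)-3,4-dihydro-2H-pyran-6-yl diphenyl phosphate | O=P(Oc1ccccc1)(Oc1ccccc1)OC1=CC[C@@H](OCOC)[C@@H](c2ccc(OCc3ccccc3)c(OCc3ccccc3)c2)O1 | intermediate
13 | (2R,3R)-2-[3,4-bis(benzyloxy)phenyl]-3-(methoxymethoxy)-6-(trimethylstannyl)-3,4-dihydro-2H-pyran | C[Sn](C)(C)C1=CC[C@@H](OCOC)[C@@H](c2ccc(OCc3ccccc3)c(OCc3ccccc3)c2)O1 | intermediate
14 | chloroacetyl chloride | O=C(Cl)CCl | starting material
15 | ethoxyacetylene | C#COCC | starting material
16 | chloroketene | O=C=CCl | intermediate (not isolated)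
17 | 4-chloro-3-ethoxycyclobut-2-en-1-one (racemic) | O=C1C=C(OCC)C1Cl | intermediate
18 | 3-(benzyloxy)-4-chlorocyclobut-2-en-1-one (racemic) | O=C1C=C(OCc2ccccc2)C1Cl | intermediate
19 | 3-(benzyloxy)-4-[(2R,3R)-2-[3,4-bis(benzyloxy)phenyl]-3-(methoxymethoxy)-3,4-dihydro-2H-pyran-6-yl]cyclobut-2-en-1-one (both C4 epimers) | O=C1C=C(OCc2ccccc2)C1C1=CC[C@@H](OCOC)[C@@H](c2ccc(OCc3ccccc3)c(OCc3ccccc3)c2)O1 | intermediate (not isolated)
20 | (E)-3-(benzyloxy)-4-[(2R,3R)-2-[3,4-bis(benzyloxy)phenyl]-3-(methoxymethoxy)-3,4-dihydro-2H-pyran-6-yl]buta-1,3-dien-1-one | O=C=C/C(OCc1ccccc1)=C\C1=CC[C@@H](OCOC)[C@@H](c2ccc(OCc3ccccc3)c(OCc3ccccc3)c2)O1 | intermediate (not isolated)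
21 | (2R,3R)-7-(benzyloxy)-2-[3,4-bis(benzyloxy)phenyl]-3-(methoxymethoxy)-2,3,4,4a-tetrahydro-5H-chromen-5-one (C4a unassigned) | O=C1C=C(OCc2ccccc2)C=C2C1C[C@@H](OCOC)[C@@H](c1ccc(OCc3ccccc3)c(OCc3ccccc3)c1)O2 | intermediate (not isolated)
22 | (2R,3R)-7-(benzyloxy)-2-[3,4-bis(benzyloxy)phenyl]-3-(methoxymethoxy)chroman-5-ol | Oc1cc(OCc2ccccc2)cc2c1C[C@@H](OCOC)[C@@H](c1ccc(OCc3ccccc3)c(OCc3ccccc3)c1)O2 | intermediate
23 | (2R,3R)-7-(benzyloxy)-2-[3,4-bis(benzyloxy)phenyl]chromane-3,5-diol | Oc1cc(OCc2ccccc2)cc2c1C[C@@H](O)[C@@H](c1ccc(OCc3ccccc3)c(OCc3ccccc3)c1)O2 | intermediate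
24 | 3,4,5-tris(benzyloxy)benzoic acid | O=C(O)c1cc(OCc2ccccc2)c(OCc2ccccc2)c(OCc2ccccc2)c1 | starting material
25 | 3,4,5-tris(benzyloxy)benzoyl chloride | O=C(Cl)c1cc(OCc2ccccc2)c(OCc2ccccc2)c(OCc2ccccc2)c1 | intermediate
26 | (2R,3R)-7-(benzyloxy)-2-[3,4-bis(benzyloxy)phenyl]-3-hydroxychroman-5-yl 3,4,5-tris(benzyloxy)benzoate | O=C(Oc1cc(OCc2ccccc2)cc2c1C[C@@H](O)[C@@H](c1ccc(OCc3ccccc3)c(OCc3ccccc3)c1)O2)c1cc(OCc2ccccc2)c(OCc2ccccc2)c(OCc2ccccc2)c1 | intermediate (not isolated)
27 | 7,3',4'-tri-O-benzyl-epicatechin 3,5-bis[3,4,5-tris(benzyloxy)benzoate] | O=C(Oc1cc(OCc2ccccc2)cc2c1C[C@@H](OC(=O)c1cc(OCc3ccccc3)c(OCc3ccccc3)c(OCc3ccccc3)c1)[C@@H](c1ccc(OCc3ccccc3)c(OCc3ccccc3)c1)O2)c1cc(OCc2ccccc2)c(OCc2ccccc2)c(OCc2ccccc2)c1 | intermediate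
28 | epicatechin 3,5-di-O-gallate | O=C(Oc1cc(O)cc2c1C[C@@H](OC(=O)c1cc(O)c(O)c(O)c1)[C@@H](c1ccc(O)c(O)c1)O2)c1cc(O)c(O)c(O)c1 | target

**Step count**

Total: 13 steps. Longest linear sequence: 10 steps (steps 1–6, 9, 10, 12, 13). Steps 7–8 and step 11 are side branches.

**Three steps most likely to fail**

Step 8 (alkoxy exchange). The acid may move the ring double bond toward the chlorine-bearing carbon through enolisation, or benzyl alcohol may open the strained ring by attack at the carbonyl, instead of exchanging the alkoxy group. Fallback: bring the benzyl ether in with the alkyne, so that no exchange is needed. Benzyl alcohol, KH and trichloroethylene should give benzyl (E)-1,2-dichlorovinyl ether F1. Two equivalents of n-BuLi at −78 °C followed by methanol should give benzyl ethynyl ether F2, which is kept cold and used at once because it rearranges on warming. Chloroketene 16, generated from 14 and Et3N as in step 7, should then add to F2 to give 18 directly. This fallback sets out from 14 and comes back to the route at 18.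

Step 9 (coupling and benzannulation). Protonolysis of the carbon–tin bond of the electron-rich stannane may outrun transmetalation, or the ketene may be consumed by dimerisation or by addition of the phenolic product before the 6π closure. Fallback: make the two ring A bonds one after the other by known polar chemistry.
- Stannane 13 is coupled (Pd(PPh3)4, THF) with the allylic chloride methyl (E)-3-(benzyloxy)-4-chlorobut-2-enoate F3, itself made from methyl 4-chloroacetoacetate and benzyl alcohol under acid catalysis. This should form C8–C8a in methyl (E)-3-(benzyloxy)-4-[(2R,3R)-2-[3,4-bis(benzyloxy)phenyl]-3-(methoxymethoxy)-3,4-dihydro-2H-pyran-6-yl]but-2-enoate F4.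
- LiOH should give the corresponding acid F5, and 1-chloro-N,N,2-trimethylprop-1-en-1-amine should give the acid chloride F6 under neutral conditions.
- Et3N should then remove HCl by 1,4-elimination (C8–H and the acyl chloride) to give the same dienylketene 20, which closes C4a–C5 through 21 to 22. A wrong alkene geometry in the ketene can correct itself through reversible closure to 19.

This fallback sets out from 13 and comes back to the route at 22.

Step 10 (MOM removal). The methoxymethyl cation may be captured by the electron-rich ring A, or the Lewis acid may ionise the benzylic C2–O1 bond and erode the cis relationship. Fallback: acylate O5 before unmasking O3, so that ring A is deactivated by an aryl ester during the acetal cleavage. Phenol 22 and acid chloride 25 (Et3N, DMAP) should give (2R,3R)-7-(benzyloxy)-2-[3,4-bis(benzyloxy)phenyl]-3-(methoxymethoxy)chroman-5-yl 3,4,5-tris(benzyloxy)benzoate F7. Cleavage of its MOM ether (ZnBr2, n-PrSH, or Me3SiBr at low temperature) should give the monoester 26, which is acylated at O3 with 25 to give 27. This fallback sets out from 22 and comes back to the route at 27.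

**Further compounds**

F1 | step 8 | benzyl (E)-1,2-dichlorovinyl ether | Cl/C=C(/Cl)OCc1ccccc1
F2 | step 8 | benzyl ethynyl ether | C#COCc1ccccc1
F3 | step 9 | methyl (E)-3-(benzyloxy)-4-chlorobut-2-enoate | COC(=O)/C=C(\CCl)OCc1ccccc1
F4 | step 9 | methyl (E)-3-(benzyloxy)-4-[(2R,3R)-2-[3,4-bis(benzyloxy)phenyl]-3-(methoxymethoxy)-3,4-dihydro-2H-pyran-6-yl]but-2-enoate | COC(=O)/C=C(\CC1=CC[C@@H](OCOC)[C@@H](c2ccc(OCc3ccccc3)c(OCc3ccccc3)c2)O1)OCc1ccccc1
F5 | step 9 | (E)-3-(benzyloxy)-4-[(2R,3R)-2-[3,4-bis(benzyloxy)phenyl]-3-(methoxymethoxy)-3,4-dihydro-2H-pyran-6-yl]but-2-enoic acid | O=C(O)/C=C(\CC1=CC[C@@H](OCOC)[C@@H](c2ccc(OCc3ccccc3)c(OCc3ccccc3)c2)O1)OCc1ccccc1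
F6 | step 9 | (E)-3-(benzyloxy)-4-[(2R,3R)-2-[3,4-bis(benzyloxy)phenyl]-3-(methoxymethoxy)-3,4-dihydro-2H-pyran-6-yl]but-2-enoyl chloride | O=C(Cl)/C=C(\CC1=CC[C@@H](OCOC)[C@@H](c2ccc(OCc3ccccc3)c(OCc3ccccc3)c2)O1)OCc1ccccc1
F7 | step 10 | (2R,3R)-7-(benzyloxy)-2-[3,4-bis(benzyloxy)phenyl]-3-(methoxymethoxy)chroman-5-yl 3,4,5-tris(benzyloxy)benzoate | O=C(Oc1cc(OCc2ccccc2)cc2c1C[C@@H](OCOC)[C@@H](c1ccc(OCc3ccccc3)c(OCc3ccccc3)c1)O2)c1cc(OCc2ccccc2)c(OCc2ccccc2)c(OCc2ccccc2)c1
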